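**Ratio clock.** The constants of the candidate steps are hidden, but the green run gives a reading of how fast the two substrates part, and the excess asked for can be reckoned from that reading.

the same everywhere: gas 170 mM (held); free catalyst 15 mM
- green: left-handed substrate 2.1 M; right-handed substrate 2.1 M; run made earlier
- flask: left-handed substrate 1.5 M; right-handed substrate 1.5 M; time 8.0 d

- green (time / d: right-handed substrate / %, left-handed substrate / %): 0.500: 50, 24; 0.833: 49, 13; 1.25: 47, 8; 2.50: 49, 0; 4.00: 49, 0; 6.00: 45, 0

(each reading ± 1.5 percentage points)

- whether the excess of right-handed substrate over left-handed substrate among what is left of the two reaches 98% by 8.0 d (yes / no)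
- the highest excess of right-handed substrate over left-handed substrate among what is left of the two up to 8.0 d

- free catalyst is single-handed; left-handed substrate and right-handed substrate are mirror images of each other, charged as a racemate, each of them at the stated concentration
- at the start none of reagent is dissolved
- candidate steps: free catalyst + left-handed substrate <-> catalyst intermediate A; free catalyst + right-handed substrate <-> catalyst intermediate B; reagent + catalyst intermediate A -> free catalyst + left-handed product; reagent + catalyst intermediate B -> free catalyst + right-handed product; free catalyst -> spent catalyst; gas <-> reagent; 2 reagent -> self-condensation product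

**Two readings.** Both substrates start equal, so the natural logarithm of c(right-handed substrate) over c(left-handed substrate) starts at zero, and that logarithm divided by the elapsed time measures how fast the two part. The green reading at 0.500 d gives 1.47 d⁻¹, and the separate reading at 1.25 d gives 1.42 d⁻¹. Their mean, 1.44 d⁻¹, is the ratio clock, read as the difference of two pseudo-first-order constants.

**Own reckoning.** An excess of 98% needs that logarithm to reach 4.60, so the green clock, carried unchanged into the flask, arrives after 3.19 d, earlier than 8.0 d. At that excess the green c(left-handed substrate) would stand at 0.49 percentage points, less than the scatter of 1.5 points, so this step rests on the reckoning and not on a reading. At 8.0 d the clock puts left-handed over right-handed substrate at 9.75 × 10⁻⁶.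

**The forecast.** The forecast answers yes, with a top of 99.9%, and it passes the level around 3 d: “The flask has the same catalyst and gas and less substrate, so it should be at least as fast.”

**Result.** The flask answers yes, with a top of >99.9%.

    free catalyst + left-handed substrate ⇌ catalyst intermediate A (K = 0.210 M⁻¹, k = 0.204 M⁻¹ s⁻¹)
    free catalyst + right-handed substrate ⇌ catalyst intermediate B (K = 0.134 M⁻¹, k = 0.178 M⁻¹ s⁻¹)
    reagent + catalyst intermediate A → free catalyst + left-handed product (k = 0.0533 M⁻¹ s⁻¹)
    reagent + catalyst intermediate B → free catalyst + right-handed product (k = 5.87 × 10⁻⁴ M⁻¹ s⁻¹)
    free catalyst → spent catalyst (k = 1.09 × 10⁻⁸ s⁻¹)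
    gas ⇌ reagent, rate k6*(csat - [reagent]) (kL = 0.00362 s⁻¹)
    2 reagent → self-condensation product (k = 2.31 × 10⁻⁴ M⁻¹ s⁻¹)

**Clock again.** The flask reaches the wanted excess at 2.48 d, so its own ratio clock, averaged from the start, is 1.85 d⁻¹, faster than the green reading of 1.44 d⁻¹. Right-handed substrate then stands at 48.3% of the two charged together, and at 8.00 d the flask holds 44.7%.

(The numbers in the tables are calculated for substances that don't exist, noise included.)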